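**Plan**

1. Atom labels: ring A (five-membered) = C1 (quaternary, CH3), C2 (OAc), C3, C4 (OH, i-Pr), C5 (H). Ring B (seven-membered) = C5, C6 (O-vanilloyl), C7, C8 (CH3), C9, C10, C1, with the oxirane on C8–C9. β is the face of the C1 methyl, so the target is 1β-CH3, 2α-OAc, 4β-OH, 5α-H, 6α-O-acyl, 8α,9α-epoxy.
2. Cuts, in order: the two acyl–O bonds (O6–vanilloyl, O2–acetyl) and the oxirane C–O bonds. Written with C8=C9 and a C5=C6 enol ether, ring B is a cyclohepta-1,4-diene, the retron of a cis-divinylcyclopropane Cope rearrangement, so C1–C10 and C7–C8 are cut next (C6–C8 exists only in the cyclopropane).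
3. This leaves a vinylcarbenoid C8–C9=C10, whose ester carbon becomes the C8 methyl, and a ring A diene C7H2=C6(OSi)–C5=C1(CH3). Removing C7 and exchanging the C1–C5 bond for C1–C6 maps C1–C6, CH3 and i-Pr onto (S)-terpinen-4-ol.
4. Forward: ring A by ozonolysis/aldol ring contraction, C7 by Grignard addition, O2 by allylic oxidation after the contraction. Ring B follows in one operation from the diene and methyl 2-diazobut-3-enoate, then ester to methyl, C6 ketone to alcohol, epoxide, vanillate.
5. Stereochemistry: C4 comes from the chiral pool and C2 from a CBS reduction. C1 is relayed from C4: O4 and O6 are tied through one silicon atom, so the boat transition state can form only on the α face, and the chiral rhodium catalyst steers the cyclopropanation to that face. C5 is set by α-face protonation, C6 by hydride delivered from the 4β-OH, and C8/C9 by peracid attack anti to the C1 methyl.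

Key step: step 14

Assumption: (S)-(+)-terpinen-4-ol is taken as enantiomerically pure. Any (R)-alcohol carried along would emerge from the reagent-controlled reduction of step 8 as the cis-diol diastereomer and be removed there.
Assumption: the sense of induction of Rh2(DOSP)4 known for styrene and dienes is taken to hold for the exocyclic enol ether of the diene. On that basis the (S)-catalyst is the matched one.

**Step 1**
Reactants: 1 (S)-(+)-terpinen-4-ol
Product: 2 (S)-terpinen-4-ol triethylsilyl ether
Conditions: Et3SiOTf, 2,6-lutidine, CH2Cl2, 0 °C to rt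
Reagents that add atoms: triethylsilyl trifluoromethanesulfonate, CC[Si](CC)(CC)OS(=O)(=O)C(F)(F)F
Why: Silyl triflate/lutidine O-silylation is the standard way to cap a hindered tertiary alcohol, and the ether shuts off retro-aldol cleavage and hemiketal formation in steps 2 to 6 while C4 is untouched.

**Step 2**
Reactants: 2 (S)-terpinen-4-ol triethylsilyl ether
Product: 4 (S)-3-isopropyl-6-oxo-3-(triethylsilyloxy)heptanal, via secondary ozonide 3 (not isolated)
Conditions: O3, CH2Cl2, −78 °C; then Me2S, −78 °C to rt
Reagents that add atoms: ozone, [O-][O+]=O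
Why: Criegee ozonolysis with reductive work-up cleaves the only C=C (C1=C6) into the C1 methyl ketone and the C6 aldehyde under neutral conditions that leave the silyl ether alone.

**Step 3**
Reactants: 4 (S)-3-isopropyl-6-oxo-3-(triethylsilyloxy)heptanal
Product: 5 (R)-5-isopropyl-2-methyl-5-(triethylsilyloxy)cyclopent-1-ene-1-carbaldehyde
Conditions: piperidine (0.5 equiv), AcOH (0.5 equiv), toluene, 60 °C
Reagents that add atoms: none
Why: In this amine/acid-catalysed intramolecular aldol condensation the aldehyde enamine attacks the C1 ketone through C5 (5-enolexo) and water is lost from C1, the mode known for 6-oxoheptanals made from 1-methylcyclohexenes; the weakly acidic medium and the poor leaving ability of the silyloxy group should keep O4 in place.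

**Step 4**
Reactants: 5 (R)-5-isopropyl-2-methyl-5-(triethylsilyloxy)cyclopent-1-ene-1-carbaldehyde
Product: 6 1-[(R)-5-isopropyl-2-methyl-5-(triethylsilyloxy)cyclopent-1-en-1-yl]ethanol (both C6 epimers)
Conditions: MeMgBr, Et2O, −78 to 0 °C
Reagents that add atoms: methylmagnesium bromide, C[Mg]Br
Why: Grignard 1,2-addition to the enal brings in C7, and the new carbinol centre does not matter because step 5 erases it.

**Step 5**
Reactants: 6 1-[(R)-5-isopropyl-2-methyl-5-(triethylsilyloxy)cyclopent-1-en-1-yl]ethanol
Product: 7 1-[(R)-5-isopropyl-2-methyl-5-(triethylsilyloxy)cyclopent-1-en-1-yl]ethanone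
Conditions: Dess–Martin periodinane, CH2Cl2, rt
Reagents that add atoms: none
Why: Dess–Martin oxidation converts hindered secondary allylic alcohols into enones under mild conditions that do not ionise the allylic C4–O bond.

**Step 6**
Reactants: 7 1-[(R)-5-isopropyl-2-methyl-5-(triethylsilyloxy)cyclopent-1-en-1-yl]ethanone
Product: 8 (R)-3-acetyl-4-isopropyl-2-methyl-4-(triethylsilyloxy)cyclopent-2-en-1-one
Conditions: Rh2(cap)4 (dirhodium tetrakis(caprolactamate), 1 mol %), t-BuOOH (in decane), K2CO3 (0.5 equiv), CH2Cl2, rt
Reagents that add atoms: tert-butyl hydroperoxide, CC(C)(C)OO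
Why: Radical allylic oxidation with t-BuOOH under Rh2(cap)4 catalysis is known to turn 1-acylcycloalkenes into ene-diones, C2 is the only allylic ring CH2, and because the oxygen enters after the ring contraction the reaction never passes through the mirror-symmetric allyl radical that the same oxidation of the cyclohexene would give, so C4 keeps its configuration.

**Step 7**
Reactants: 8 (R)-3-acetyl-4-isopropyl-2-methyl-4-(triethylsilyloxy)cyclopent-2-en-1-one
Product: 9 (R)-3-acetyl-4-hydroxy-4-isopropyl-2-methylcyclopent-2-en-1-one
Conditions: HF·pyridine, THF, 0 °C to rt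
Reagents that add atoms: none
Why: Acidic fluoride desilylation frees the 4β-OH without base, which matters because the alkoxide of this β-hydroxy ketone could open by retro-aldol cleavage.

**Step 8**
Reactants: 9 (R)-3-acetyl-4-hydroxy-4-isopropyl-2-methylcyclopent-2-en-1-one
Product: 10 1-[(3S,5R)-3,5-dihydroxy-5-isopropyl-2-methylcyclopent-1-en-1-yl]ethanone (2α,4β-diol)
Conditions: (R)-2-methyl-CBS-oxazaborolidine (0.3 equiv), catecholborane, toluene, −78 °C
Reagents that add atoms: none
Why: In this Corey–Bakshi–Shibata reduction the (R)-catalyst reads the C1=C5 side as the large and C3H2 as the small substituent and delivers hydride to the β face of C2=O (also the face anti to the isopropyl group), setting 2α-OH (S), while the acetyl carbonyl, flanked by the C1 methyl and the fully substituted C4 and twisted out of conjugation, should react much more slowly.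

**Step 9**
Reactants: 10 1-[(3S,5R)-3,5-dihydroxy-5-isopropyl-2-methylcyclopent-1-en-1-yl]ethanone
Product: 11 (1S,4R)-3-acetyl-4-hydroxy-4-isopropyl-2-methylcyclopent-2-en-1-yl acetate
Conditions: Ac2O, pyridine, DMAP (cat.), CH2Cl2, 0 °C
Reagents that add atoms: acetic anhydride, CC(=O)OC(C)=O
Why: DMAP-catalysed acylation takes the secondary allylic alcohol and leaves the tertiary 4-OH free, and the small acetate masks O2 up to step 14 and is removed at no extra cost in step 15.

**Step 10**
Reactants: 11 (1S,4R)-3-acetyl-4-hydroxy-4-isopropyl-2-methylcyclopent-2-en-1-yl acetate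
Product: 12 O4,O6-diisopropylsilylene-bridged 2-silyloxydiene (C7H2=C6(O)–C5=C1(CH3); 2α-OAc)
Conditions: i-Pr2Si(OTf)2 (1.1 equiv), Et3N (4 equiv), CH2Cl2 (dilute), −78 to 0 °C
Reagents that add atoms: diisopropylsilyl bis(trifluoromethanesulfonate), CC(C)[Si](OS(=O)(=O)C(F)(F)F)(OS(=O)(=O)C(F)(F)F)C(C)C
Why: Proposed new method: the ditriflate first silylates either the 4-OH or the acetyl oxygen, the remaining Si–OTf is then held next to the second oxygen, and closure to the six-membered 1,3,2-dioxasiline ring (C4–C5–C6–O–Si–O) with loss of a C7 proton to Et3N should outrun intermolecular silylation. The closest known reaction types are the R3SiOTf/Et3N conversion of 1-acylcycloalkenes into 2-silyloxydienes by α′-deprotonation and the bridging of 1,3-diols with R2Si(OTf)2.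

**Step 11**
Reactants: 13 methyl acetoacetate
Product: 14 methyl 2-diazo-3-oxobutanoate
Conditions: 4-acetamidobenzenesulfonyl azide, Et3N, MeCN, rt
Reagents that add atoms: 4-acetamidobenzenesulfonyl azide, CC(=O)Nc1ccc(cc1)S(=O)(=O)N=[N+]=[N-]
Why: Regitz diazo transfer to the active methylene group of a β-keto ester is a routine reaction.

**Step 12**
Reactants: 14 methyl 2-diazo-3-oxobutanoate
Product: 15 methyl 2-diazo-3-hydroxybutanoate (racemic)
Conditions: NaBH4, MeOH, 0 °C
Reagents that add atoms: none
Why: Borohydride reduces the ketone and spares the diazo ester, and the racemic carbinol centre disappears in step 13.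

**Step 13**
Reactants: 15 methyl 2-diazo-3-hydroxybutanoate
Product: 16 methyl 2-diazobut-3-enoate
Conditions: POCl3, Et3N, CH2Cl2, 0 °C; kept cold and used at once as a hexane solution
Reagents that add atoms: none
Why: Phosphorylation of the alcohol followed by base-induced elimination is the established dehydration route to the parent vinyldiazoacetate, which has to be used fresh because it slowly cyclises to a pyrazole.

**Step 14**
Reactants: 12 O4,O6-diisopropylsilylene-bridged 2-silyloxydiene; 16 methyl 2-diazobut-3-enoate
Product: 18 silylene-bridged hydroazulene-5,8-diene 8-methyl ester (1β-CH3; 2α-OAc), via spiro cis-divinylcyclopropane 17 (not isolated)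
Conditions: 16 (3 equiv) added over 3 h to 12 and Rh2(S-DOSP)4 (dirhodium tetrakis[(S)-N-(4-dodecylphenylsulfonyl)prolinate], 2 mol %), hexanes, −20 °C to rt; then toluene, 80 °C
Reagents that add atoms: none
Why: Rh2(S-DOSP)4 expels N2 from 16 and the donor/acceptor vinylcarbenoid adds through its carbene carbon C8 to the exocyclic C6=C7 enol ether in a concerted but asynchronous [2+1] step (C7–C8 ahead of C6–C8) to give 17, which rearranges by a boat [3,3] shift in which C10 bonds to C1 while C6–C8 breaks; the closest known reaction type is the tandem cyclopropanation/Cope rearrangement, a formal (4+3) cycloaddition, of vinyldiazoacetates with 2-silyloxydienes and with 1-vinyl-2-methylcycloalkenes. The three-membered ring is closed by carbene addition and is only transient, and ring B is closed by the sigmatropic ring expansion, that is by C1–C10 bond formation within the array C1=C5–C6–C8–C9=C10. C1 is the only new stereocentre that survives: in the boat transition state the breaking C6–C8 bond must stand perpendicular to the C1=C5 plane with O6 on the opposite side, and since silicon holds O6 on the side of the 4β-oxygen, C8–C10 can lie only under the α face, so C10 bonds α and the methyl group ends up β. The catalyst is there to send the carbenoid to the α face of C6=C7, because the β-face adduct cannot reach this geometry and would be lost rather than give the C1 epimer, while a trans-divinyl isomer should converge on warming through epimerisation of the donor–acceptor C6–C8 bond. Chemoselectivity for C6=C7 follows from its being terminal and the most electron-rich double bond, whereas C1=C5 is tetrasubstituted. Reaction at the carbene carbon instead of the vinylogous C10 is favoured by the hydrocarbon solvent, the electron-rich carboxylate catalyst and the slow addition of 16.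

**Step 15**
Reactants: 18 silylene-bridged hydroazulene-5,8-diene 8-methyl ester
Product: 19 silylene-bridged diene diol (C8–CH2OH; 2α-OH)
Conditions: i-Bu2AlH (6 equiv), CH2Cl2, −78 °C; aq. potassium sodium tartrate
Reagents that add atoms: none
Why: i-Bu2AlH reduces the conjugated ester to the allylic alcohol in 1,2-fashion and cleaves the acetate in the same operation, while the hindered tetrasubstituted silyl enol ether is inert to hydride at low temperature.

**Step 16**
Reactants: 19 silylene-bridged diene diol
Product: 21 silylene-bridged 8-methyl diene alcohol (2α-OH), via allylic mesylate 20 (not isolated)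
Conditions: MsCl (1.1 equiv), Et3N, CH2Cl2, −40 °C; then LiEt3BH, THF, −40 to 0 °C
Reagents that add atoms: methanesulfonyl chloride, CS(=O)(=O)Cl (its atoms stay only in 20)
Why: Sulfonylation picks the primary allylic alcohol (the 2α-OH is secondary and neopentylic) and SN2 displacement by LiEt3BH turns CH2OH into the C8 methyl group without moving the C8=C9 double bond.

**Step 17**
Reactants: 21 silylene-bridged 8-methyl diene alcohol
Product: 22 silylene-bridged 8-methyl diene 2α-acetate
Conditions: Ac2O, Et3N, DMAP, CH2Cl2, rt
Reagents that add atoms: acetic anhydride, CC(=O)OC(C)=O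
Why: DMAP-catalysed acetylation of the only free hydroxyl installs the final 2α-acetate now that no ester-cleaving hydride step remains.

**Step 18**
Reactants: 22 silylene-bridged 8-methyl diene 2α-acetate
Product: 24 trans-fused β-hydroxy ketone (C6=O; 5α-H; 4β-OH; 2α-OAc; C8=C9), via O4-fluorodiisopropylsilyl ketone 23 (not isolated)
Conditions: Bu4NF (2.5 equiv), AcOH (3 equiv), THF, −20 to 0 °C
Reagents that add atoms: tetrabutylammonium fluoride, CCCC[N+](CCCC)(CCCC)CCCC.[F-] (its fluorine stays only in 23)
Why: In this buffered silyl enol ether cleavage fluoride expels the better leaving group, the enol oxygen, first, so C5 is protonated by AcOH while O4 still carries the bulky fluorosilyl group; with that group and the C1 methyl on the β face the proton should arrive from the α face and give the trans-fused ketone, also expected to be the more stable epimer (C6 anti to isopropyl), and the cold buffered medium keeps C8=C9 out of conjugation and O4 in place.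

**Step 19**
Reactants: 24 trans-fused β-hydroxy ketone
Product: 25 4β,6α-diol (2α-OAc; C8=C9)
Conditions: Me4NBH(OAc)3, MeCN/AcOH 1:1, −25 °C
Reagents that add atoms: none
Why: In the Evans–Saksena reduction the 4β-OH exchanges onto boron and hands hydride to the β face of C6=O through a six-membered transition state, giving 6β-H and 6α-OH (1,3-anti), while acetate and alkene are inert.

**Step 20**
Reactants: 25 4β,6α-diol
Product: 26 8α,9α-epoxy-4β,6α-diol (2α-OAc)
Conditions: mCPBA, CH2Cl2/aq. NaHCO3 (two-phase), 0 °C
Reagents that add atoms: 3-chloroperoxybenzoic acid, OOC(=O)c1cccc(Cl)c1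
Why: In this Prilezhaev epoxidation the axial C1 methyl covers the β face of C8=C9 in the chair cycloheptene of the trans-fused system and the equatorial 6α-OH can hydrogen-bond the peracid on the α face, so oxygen should be delivered α at both C8 and C9.

**Step 21**
Reactants: 27 vanillic acid
Product: 29 4-benzyloxy-3-methoxybenzoic acid, via benzyl 4-benzyloxy-3-methoxybenzoate 28 (not isolated)
Conditions: BnBr (2.2 equiv), K2CO3, DMF, 60 °C; then NaOH, MeOH/H2O, 60 °C; HCl
Reagents that add atoms: benzyl bromide, BrCc1ccccc1; sodium hydroxide, [Na+].[OH-]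
Why: Williamson benzylation of phenol and acid followed by saponification of the benzyl ester gives a phenol mask that is inert to carbodiimide/DMAP acylation, unlike an aryl acetate.

**Step 22**
Reactants: 26 8α,9α-epoxy-4β,6α-diol; 29 4-benzyloxy-3-methoxybenzoic acid
Product: 30 O-benzyl ether of the target
Conditions: DCC, DMAP, CH2Cl2, rt
Reagents that add atoms: none
Why: Steglich esterification acylates the only secondary hydroxyl (6α-OH) with retention at C6, the tertiary 4-OH being unreactive and the epoxide stable to these neutral conditions.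

**Step 23**
Reactants: 30 O-benzyl ether of the target
Product: 31 CNP0241679.3 (target)
Conditions: H2 (1 atm), 10% Pd/C, EtOAc, rt
Reagents that add atoms: none
Why: Catalytic hydrogenolysis removes the aryl benzyl ether under neutral conditions that leave a trialkyl-substituted epoxide, the two esters and the tertiary alcohol untouched.

**Compound list**

1 | (S)-(+)-terpinen-4-ol | CC1=CC[C@](O)(C(C)C)CC1 | starting material
2 | (S)-terpinen-4-ol triethylsilyl ether | CC1=CC[C@](O[Si](CC)(CC)CC)(C(C)C)CC1 | intermediate
3 | secondary ozonide of 2 (1,2,4-trioxolane across C1 and C6) | CC12CC[C@@](O[Si](CC)(CC)CC)(C(C)C)CC(OO1)O2 | intermediate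
4 | (S)-3-isopropyl-6-oxo-3-(triethylsilyloxy)heptanal | CC(=O)CC[C@@](O[Si](CC)(CC)CC)(C(C)C)CC=O | intermediate
5 | (R)-5-isopropyl-2-methyl-5-(triethylsilyloxy)cyclopent-1-ene-1-carbaldehyde | O=CC1=C(C)CC[C@@]1(O[Si](CC)(CC)CC)C(C)C | intermediate
6 | 1-[(R)-5-isopropyl-2-methyl-5-(triethylsilyloxy)cyclopent-1-en-1-yl]ethanol, both C6 epimers | CC(O)C1=C(C)CC[C@@]1(O[Si](CC)(CC)CC)C(C)C | intermediate
7 | 1-[(R)-5-isopropyl-2-methyl-5-(triethylsilyloxy)cyclopent-1-en-1-yl]ethanone | CC(=O)C1=C(C)CC[C@@]1(O[Si](CC)(CC)CC)C(C)C | intermediate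
8 | (R)-3-acetyl-4-isopropyl-2-methyl-4-(triethylsilyloxy)cyclopent-2-en-1-one | CC(=O)C1=C(C)C(=O)C[C@@]1(O[Si](CC)(CC)CC)C(C)C | intermediate
9 | (R)-3-acetyl-4-hydroxy-4-isopropyl-2-methylcyclopent-2-en-1-one | CC(=O)C1=C(C)C(=O)C[C@@]1(O)C(C)C | intermediate
10 | 1-[(3S,5R)-3,5-dihydroxy-5-isopropyl-2-methylcyclopent-1-en-1-yl]ethanone (2α,4β-diol) | CC(=O)C1=C(C)[C@@H](O)C[C@@]1(O)C(C)C | intermediate
11 | (1S,4R)-3-acetyl-4-hydroxy-4-isopropyl-2-methylcyclopent-2-en-1-yl acetate | CC(=O)C1=C(C)[C@@H](OC(C)=O)C[C@@]1(O)C(C)C | intermediate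
12 | silylene-bridged 2-silyloxydiene: cyclopentene C1(CH3)=C5 with 2α-OAc and 4α-i-Pr; C5 carries C6(=C7H2), whose oxygen is joined through Si(i-Pr)2 to the 4β-oxygen | C=C1O[Si](C(C)C)(C(C)C)O[C@@]2(C(C)C)C[C@H](OC(C)=O)C(C)=C12 | intermediate
13 | methyl acetoacetate | COC(=O)CC(C)=O | starting material
14 | methyl 2-diazo-3-oxobutanoate | COC(=O)C(=[N+]=[N-])C(C)=O | intermediate
15 | methyl 2-diazo-3-hydroxybutanoate (racemic) | COC(=O)C(=[N+]=[N-])C(C)O | intermediate
16 | methyl 2-diazobut-3-enoate | C=CC(=[N+]=[N-])C(=O)OC | intermediate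
17 | spiro cis-divinylcyclopropane: cyclopropane C6–C7–C8 spiro at C6 on the dioxasiline ring, C8 on the α side bearing CO2Me and a vinyl group cis to C5 | COC(=O)[C@]1(C=C)C[C@]12O[Si](C(C)C)(C(C)C)O[C@@]3(C(C)C)C[C@H](OC(C)=O)C(C)=C23 | intermediate
18 | hydroazulene 1,4-diene: C8–CO2Me, C8=C9, C5=C6, 1β-CH3, 2α-OAc, 4α-i-Pr, O4 and O6 bridged by Si(i-Pr)2 | COC(=O)C1=CC[C@@]2(C)[C@@H](OC(C)=O)C[C@]3(C(C)C)O[Si](C(C)C)(C(C)C)OC(C1)=C23 | intermediate
19 | as 18 with C8–CH2OH and 2α-OH | OCC1=CC[C@@]2(C)[C@@H](O)C[C@]3(C(C)C)O[Si](C(C)C)(C(C)C)OC(C1)=C23 | intermediate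
20 | as 19 with C8–CH2OMs | CS(=O)(=O)OCC1=CC[C@@]2(C)[C@@H](O)C[C@]3(C(C)C)O[Si](C(C)C)(C(C)C)OC(C1)=C23 | intermediate
21 | as 19 with C8–CH3 (2α-OH) | CC1=CC[C@@]2(C)[C@@H](O)C[C@]3(C(C)C)O[Si](C(C)C)(C(C)C)OC(C1)=C23 | intermediate
22 | as 21 with 2α-OAc | CC1=CC[C@@]2(C)[C@@H](OC(C)=O)C[C@]3(C(C)C)O[Si](C(C)C)(C(C)C)OC(C1)=C23 | intermediate
23 | trans-fused C6 ketone, 5α-H, 4β-OSiF(i-Pr)2, 2α-OAc, C8=C9 | CC1=CC[C@@]2(C)[C@@H](OC(C)=O)C[C@@](O[Si](F)(C(C)C)C(C)C)(C(C)C)[C@@H]2C(=O)C1 | intermediate
24 | trans-fused β-hydroxy ketone: C6=O, 5α-H, 4β-OH, 2α-OAc, C8=C9 | CC1=CC[C@@]2(C)[C@@H](OC(C)=O)C[C@@](O)(C(C)C)[C@@H]2C(=O)C1 | intermediate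
25 | 4β,6α-diol, 2α-OAc, C8=C9 | CC1=CC[C@@]2(C)[C@@H](OC(C)=O)C[C@@](O)(C(C)C)[C@@H]2[C@@H](O)C1 | intermediate
26 | 8α,9α-epoxy-4β,6α-diol, 2α-OAc | O[C@H]2C[C@@]3(C)O[C@H]3C[C@@]3(C)[C@@H](OC(C)=O)C[C@@](O)(C(C)C)[C@H]23 | intermediate
27 | vanillic acid | COc1cc(C(=O)O)ccc1O | starting material
28 | benzyl 4-benzyloxy-3-methoxybenzoate | COc1cc(C(=O)OCc2ccccc2)ccc1OCc1ccccc1 | intermediate
29 | 4-benzyloxy-3-methoxybenzoic acid | COc1cc(C(=O)O)ccc1OCc1ccccc1 | intermediate
30 | O-benzyl ether of the target | COc1cc(C(=O)O[C@H]2C[C@@]3(C)O[C@H]3C[C@@]3(C)[C@@H](OC(C)=O)C[C@@](O)(C(C)C)[C@H]23)ccc1OCc1ccccc1 | intermediate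
31 | CNP0241679.3 | COc1cc(C(=O)O[C@H]2C[C@@]3(C)O[C@H]3C[C@@]3(C)[C@@H](OC(C)=O)C[C@@](O)(C(C)C)[C@H]23)ccc1O | target

**Step count and risks**

Total step count: 23. Longest linear sequence: 19 (steps 1–10, 14–20, 22, 23).

Steps most likely to fail:

**1. Step 10 (bears the label).**
- What may go wrong: silicon may link two molecules instead of closing the ring. The hindered tertiary hydroxyl may also react so slowly that triflate-induced ionisation of the allylic acetate, or deprotonation at a γ-position instead of C7, takes over.
- Fallback (known chemistry): it sets out from 11 and returns to the route at 12. The alcohol alone is first silylated with chlorodiisopropylsilane (i-Pr2SiHCl, imidazole, DMAP, DMF) to give the diisopropylsilyl ether F1. N-Bromosuccinimide in CH2Cl2 at 0 °C then converts Si–H into Si–Br. The bromosilane F2 is not isolated, and Et3N closes the ring by enol silylation of the neighbouring acetyl group. This joins the established stepwise route to unsymmetrical silaketals with ordinary halosilane/amine enol silylation, and silicon is already attached to one molecule before it is activated.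

**2. Step 14.**
- What may go wrong: the nucleophilic enol ether may attack the vinylogous carbon C10 of the carbenoid, which leads to five-membered or open-chain products. The diazo compound may cyclise to a pyrazole before it is consumed. Cyclopropanation may take place on the β face and drain material into isomers that cannot rearrange.
- Fallback: it sets out from 14 and 12 and returns at 18. 14 is O-silylated (t-BuMe2SiOTf, Et3N, CH2Cl2) to methyl 3-(tert-butyldimethylsilyloxy)-2-diazobut-3-enoate F3. This is a storable vinyldiazoacetate whose internal silyloxy group suppresses the vinylogous electrophilicity. With Rh2(S-PTAD)4 (dirhodium tetrakis[(S)-(1-adamantyl)(phthalimido)acetate]) it should give with 12, by the same tandem process, the C9-silyloxy cycloheptadiene F4. One equivalent of Et3N·3HF at −20 °C frees the β-keto ester F5, and NaH/PhNTf2 gives the enol triflate F6. Formate hydrogenolysis (Pd(OAc)2, PPh3, HCO2H, Et3N, DMF) then removes the C9 oxygen to give 18.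

**3. Step 18.**
- What may go wrong: facial selectivity in the protonation of C5 may be poor. O4 may be lost from the enol by β-elimination. The C8=C9 double bond may drift into conjugation with the ketone.
- Fallback: it replaces kinetic protonation by thermodynamic control, sets out from 22 and returns at 24. Desilylation as in step 18 is taken on as a mixture of 24 and its 5β-H epimer F7. DBU in toluene equilibrates both C5 and the alkene position to the trans-fused conjugated enone F8, in which C6 is cis to the small hydroxyl, anti to isopropyl and hydrogen-bonded. Me3SiOTf/Et3N removes a C9 proton, C5–H being too hindered, and gives the bis(trimethylsilyl) dienol ether F9. Bu4NF/AcOH at −78 °C protonates the dienolate kinetically at the α-carbon C7, which restores C8=C9 and leaves C5 untouched.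

**Further compounds**

F1 | step 10 | 4β-O-diisopropylsilyl (Si–H) ether of 11 | CC(=O)C1=C(C)[C@@H](OC(C)=O)C[C@@]1(O[SiH](C(C)C)C(C)C)C(C)C
F2 | step 10 | 4β-O-bromodiisopropylsilyl ether of 11 | CC(=O)C1=C(C)[C@@H](OC(C)=O)C[C@@]1(O[Si](Br)(C(C)C)C(C)C)C(C)C
F3 | step 14 | methyl 3-(tert-butyldimethylsilyloxy)-2-diazobut-3-enoate | C=C(O[Si](C)(C)C(C)(C)C)C(=[N+]=[N-])C(=O)OC
F4 | step 14 | 18 carrying a tert-butyldimethylsilyloxy group at C9 | COC(=O)C1=C(O[Si](C)(C)C(C)(C)C)C[C@@]2(C)[C@@H](OC(C)=O)C[C@]3(C(C)C)O[Si](C(C)C)(C(C)C)OC(C1)=C23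
F5 | step 14 | C9-oxo C8-ester (β-keto ester, C8 not defined) | COC(=O)C1C(=O)C[C@@]2(C)[C@@H](OC(C)=O)C[C@]3(C(C)C)O[Si](C(C)C)(C(C)C)OC(C1)=C23
F6 | step 14 | C9 enol triflate of F5 | COC(=O)C1=C(OS(=O)(=O)C(F)(F)F)C[C@@]2(C)[C@@H](OC(C)=O)C[C@]3(C(C)C)O[Si](C(C)C)(C(C)C)OC(C1)=C23
F7 | step 18 | 5β-H (cis-fused) epimer of 24 | CC1=CC[C@@]2(C)[C@@H](OC(C)=O)C[C@@](O)(C(C)C)[C@H]2C(=O)C1
F8 | step 18 | trans-fused conjugated enone (C6=O, C7=C8, 5α-H) | CC1=CC(=O)[C@H]2[C@](O)(C(C)C)C[C@H](OC(C)=O)[C@]2(C)CC1
F9 | step 18 | bis(trimethylsilyl) dienol ether (C6(OSiMe3)=C7, C8=C9, 4β-OSiMe3) | CC1=CC[C@@]2(C)[C@@H](OC(C)=O)C[C@@](O[Si](C)(C)C)(C(C)C)[C@@H]2C(O[Si](C)(C)C)=C1
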